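The runs were generated by integration from invented constants, and the scatter is random.

Start from the leftover. In the autumn run 53.1% of the substrate still stands at 50.0 h, as it did at 40.0 h.

| flask | substrate | coupling partner | remark | time |
|---|---|---|---|---|
| autumn | 1.5 M | 0.70 M | run made earlier |  |
| winter | 1.5 M | 1.6 M | run made earlier |  |
| flask | 1.5 M | 1.05 M |  | 2.5 d |

- autumn (time / h: substrate / %, target / %, isomer of the product / %): 12.0: 54.4, 34.4, 11.2; 25.0: 54.2, 34.2, 12.0; 40.0: 53.1, 35.0, 12.2; 50.0: 53.1, 35.0, 12.2
- winter (time / h: substrate / %, target / %, isomer of the product / %): 12.0: 3.4, 73.5, 24.7; 25.0: 0.4, 74.4, 25.6; 40.0: 0.9, 74.7, 25.0; 50.0: 0, 73.8, 25.4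

(each reading ± 0.5 percentage points)

- at 2.5 d, what has stopped the reaction, if anything has (it is still moving / forward and back rates have come level / the coupling partner has run out first / all of the substrate has reacted)
- part of the substrate gone at 2.5 d
- the target standing at 2.5 d, as a percentage of the substrate charged
- the isomer of the product standing at 2.5 d, as a percentage of the substrate charged

- the numbers in the tables scatter with a standard deviation of 0.5 percentage points
- steps thought possible: substrate + coupling partner -> target + by-product; target <-> isomer of the product
- the reaction counts as stopped when no species that holds the substrate changes by six tenths of a point or more over the second half of the time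

A colleague and I read that leftover differently. I read it as a charge effect. The autumn run lost 46.9% of its substrate, and [coupling partner]/[substrate] there is 46.7%. In the winter run the partner is in excess, and the substrate reads 0% at the end.

So I carry one quantity, the conversion ceiling: the smaller of [coupling partner]/[substrate] and one 70.0%. The partner is then the limiting reagent in this flask. Both runs stand still within scatter from 25.0 h, and this flask gets longer, 2.5 d, so I take the ceiling as its end.

The isomer's share of the product reads 25.6% in the winter run and 25.8% in the autumn run. I therefore expect 52.1% target and 17.9% isomer.

My colleague objects that two runs show no corner, and draws a straight line between them. With 38.9% of the way from autumn to winter, that line gives 67.5% gone, 50.1% target and 17.3% isomer. We stand 2.5 percentage points apart on conversion, and the scatter is 0.5 points, so this flask can separate us.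

The forecast takes my side with a slightly different split: the coupling partner has run out first, 70% gone, 52.2% target and 17.8% isomer, because “the partner is consumed 1:1 and then the reaction stops”.

The flask gives the coupling partner has run out first, with 70.0% gone, 52.2% target and 17.8% isomer. That is my ceiling of 70.0%.

    substrate + coupling partner → target + by-product (k = 2.90 × 10⁻⁴ L mol⁻¹ s⁻¹)
    target ⇌ isomer of the product (K = 0.340, k = 2.80 × 10⁻⁵ s⁻¹)

Substrate's half-life by coupling, 0.63 h, and target's forward half-life to isomer, 0.29 d, are both short against 2.5 d. At 2.5 d this flask holds 0% of its partner and 30% of its substrate.

My colleague's line is right at the two charges it was drawn through, autumn and winter, but the part gone in this flask stands 2.5 points above it.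

With [substrate] at 0.60 M, the ceiling is 100%, and the share gives 25.6% isomer. That neighbouring flask computes to 100% gone and 25.4% isomer, with 0% substrate and 42.9% of the partner left.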